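**Target as read from the SMILES:** (13Z)-7α-acetoxy-6β-hydroxylabda-8,13-dien-15-yl acetate, normal labdane series (5α-H, 10β-CH3), with the 6-OH and 7-OAc trans-diaxial.

**Retrosynthetic overview**
- The 6β-OH comes last, by α-face hydride reduction of a C6 ketone (the β face is blocked by the axial C10 and C4 methyls).
- The 7α-OAc and the C8=C9 alkene come together from α-oxygenation of the thermodynamic 6,8(9)-dienolate of a 7-en-6-one.
- The 7-en-6-one comes from allylic oxidation of (13Z)-labda-7,13-dien-15-yl acetate.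
- Rings A and B are closed in one enantioselective, proton-initiated cation–olefin cascade (ring A first, then ring B) of the complete (2Z,6E,10E)-geranylgeranyl acetate; the electron-poor Z-allylic acetate alkene stops the cascade at the bicycle.
- The tetraene comes in one flask from (2E,6E)-farnesyl bromide and Z-selective alkylation of dilithiated prenol.

**Assumption:** the (R)-configured binaphthol-ether·SnCl4 acid gives the 5S,10S ring fusion, as it does in ambrox-type cyclizations; if the opposite sense is found, the (S)-ligand is used.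

**Step 1**
Reactants: 1 prenol (3-methylbut-2-en-1-ol); 2 (2E,6E)-farnesyl bromide
Product: 5 (2Z,6E,10E)-3,7,11,15-tetramethylhexadeca-2,6,10,14-tetraen-1-yl acetate, via dilithiated prenol 3 (not isolated), via lithium alkoxide of geranylnerol 4 (not isolated)
Conditions: 1 (2 equiv), n-BuLi (4.2 equiv), TMEDA, Et2O/hexane, 0 °C to rt, 24 h; 2 (1 equiv), −78 to 0 °C; then Ac2O, 0 °C; AgNO3–silica chromatography
Reagents that add atoms: acetic anhydride, CC(=O)OC(C)=O
Why: Alkoxide-directed allylic lithiation of prenol removes a proton from the methyl cis to CH2OLi, and the chelated allyllithium is alkylated at its CH2 terminus by the allylic bromide (SN2), so the new trisubstituted alkene is Z; the lithium alkoxide is then O-acetylated in the same flask (dianion alkylation, then acylation).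

**Step 2**
Reactants: 5 (2Z,6E,10E)-geranylgeranyl acetate
Product: 7 (13Z)-labda-7,13-dien-15-yl acetate of the normal 5α-H/9α-H/10β-methyl series, via labd-13-en-8-yl cation 6 (not isolated)
Conditions: (R)-2-(2-fluorobenzyloxy)-2′-hydroxy-1,1′-binaphthyl·SnCl4 (1.5 equiv), toluene, −78 °C, 48 h; aq NaHCO3; AgNO3–silica chromatography
Reagents that add atoms: none
Why: Proposed new method: the chiral Lewis-acid-assisted Brønsted acid (phenolic O–H acidified by SnCl4) protonates the terminal isopropylidene on one enantioface while the 10,11- and 6,7-alkenes add anti-periplanar through a chair–chair array, which sets 5α-H, 10β-CH3 and 9α-H in one event; the Z-allylic acetate alkene is too electron-poor to trap cation 6 at −78 °C, so the cascade stops at the bicycle and kinetic E1 loss of the axial 7α-H gives the endocyclic alkene; closest known reaction type: enantioselective proton-initiated polyprenoid cyclization by binaphthol-ether·SnCl4 acids, so far terminated by hydroxyl or aryl groups and here extended to E1 termination on a complete tetraene.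

**Step 3**
Reactants: 7 (13Z)-labda-7,13-dien-15-yl acetate
Product: 8 (13Z)-6-oxolabda-7,13-dien-15-yl acetate (5α-H, 9α-H, 10β-CH3)
Conditions: CrO3 (15 equiv), 3,5-dimethylpyrazole (15 equiv), CH2Cl2, −20 °C, 4 h
Reagents that add atoms: chromium trioxide (used as its 3,5-dimethylpyrazole complex), O=[Cr](=O)=O
Why: Salmond-type allylic oxidation with the hexavalent chromium–pyrazole complex converts the ring methylene C6 next to the electron-rich C7=C8 alkene into the conjugated enone, while the side-chain alkene is deactivated by its allylic acetate; no stereocenter is formed.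

**Step 4**
Reactants: 8 (13Z)-6-oxolabda-7,13-dien-15-yl acetate
Product: 11 (13Z)-7α-acetoxy-6-oxolabda-8,13-dien-15-yl acetate, via potassium dienolate 9 (not isolated), via potassium 7α-alkoxide 10 (not isolated)
Conditions: KN(SiMe3)2 (0.95 equiv), THF, −78 to −20 °C, 1 h; trans-2-(phenylsulfonyl)-3-phenyloxaziridine (1.3 equiv), −78 °C; Ac2O (3 equiv), −78 to 0 °C; pH 7 buffer
Reagents that add atoms: trans-2-(phenylsulfonyl)-3-phenyloxaziridine (Davis oxaziridine), O=S(=O)(N1OC1c1ccccc1)c1ccccc1; acetic anhydride, CC(=O)OC(C)=O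
Why: Equilibrating γ-deprotonation gives the linear, more substituted 6,8(9)-dienolate, which is hydroxylated at its α-carbon C7 (Davis oxidation) from the α face, anti to the angular C10 methyl; this sets 7α-O and leaves the alkene at C8=C9, and the alkoxide is trapped in situ as the acetate.

**Step 5**
Reactants: 11 (13Z)-7α-acetoxy-6-oxolabda-8,13-dien-15-yl acetate
Product: 12 (13Z)-7α-acetoxy-6β-hydroxylabda-8,13-dien-15-yl acetate
Conditions: NaBH4, CeCl3·7H2O, MeOH, −78 to −40 °C
Reagents that add atoms: none
Why: In this Luche reduction hydride reaches the C6 carbonyl from the α face, because the β face is blocked by the syn-axial C10 and C4β methyls, giving the axial 6β-alcohol; the trans-diaxial 6-OH/7-OAc pair cannot undergo acyl migration.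

**Compound list**
1 | prenol (3-methylbut-2-en-1-ol) | CC(C)=CCO | starting material
2 | (2E,6E)-farnesyl bromide | CC(C)=CCC/C(C)=C/CC/C(C)=C/CBr | starting material
3 | dilithiated prenol (O-lithio; C-lithio at the methyl cis to CH2O) | [Li]C/C(C)=C\CO[Li] | intermediate
4 | lithium alkoxide of geranylnerol, (2Z,6E,10E) | CC(C)=CCC/C(C)=C/CC/C(C)=C/CC/C(C)=C\CO[Li] | intermediate
5 | (2Z,6E,10E)-geranylgeranyl acetate | CC(C)=CCC/C(C)=C/CC/C(C)=C/CC/C(C)=C\COC(C)=O | intermediate
6 | (13Z)-15-acetoxylabd-13-en-8-yl cation (5α-H, 9α-H, 10β-CH3) | CC(=O)OC/C=C(/C)CC[C@H]1[C+](C)CC[C@H]2C(C)(C)CCC[C@]12C | intermediate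
7 | (13Z)-labda-7,13-dien-15-yl acetate (5α-H, 9α-H, 10β-CH3) | CC(=O)OC/C=C(/C)CC[C@H]1C(C)=CC[C@H]2C(C)(C)CCC[C@]12C | intermediate
8 | (13Z)-6-oxolabda-7,13-dien-15-yl acetate (5α-H, 9α-H, 10β-CH3) | CC(=O)OC/C=C(/C)CC[C@H]1C(C)=CC(=O)[C@H]2C(C)(C)CCC[C@]12C | intermediate
9 | potassium 6,8(9)-dienolate of 8 (6-oxido-labda-6,8,13Z-trien-15-yl acetate) | CC(=O)OC/C=C(/C)CCC1=C(C)C=C([O-])[C@H]2C(C)(C)CCC[C@]12C.[K+] | intermediate
10 | potassium 7α-alkoxide of (13Z)-7α-hydroxy-6-oxolabda-8,13-dien-15-yl acetate | CC(=O)OC/C=C(/C)CCC1=C(C)[C@H]([O-])C(=O)[C@H]2C(C)(C)CCC[C@]12C.[K+] | intermediate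
11 | (13Z)-7α-acetoxy-6-oxolabda-8,13-dien-15-yl acetate (5α-H, 10β-CH3) | CC(=O)OC/C=C(/C)CCC1=C(C)[C@H](OC(C)=O)C(=O)[C@H]2C(C)(C)CCC[C@]12C | intermediate
12 | (13Z)-7α-acetoxy-6β-hydroxylabda-8,13-dien-15-yl acetate (5α-H, 10β-CH3) | CC(=O)OC/C=C(/C)CCC1=C(C)[C@H](OC(C)=O)[C@@H](O)[C@H]2C(C)(C)CCC[C@]12C | target

**Step count:** 5 steps in total; longest linear sequence 5 steps (from 1 or 2).

**Steps most likely to fail**

Step 2 (cyclization). Risks are a stop at the monocycle, E1 regioisomers (8(17)- and 8(9)-alkenes), ionization of the neryl-type acetate, and an ee near 80–90% that would need upgrading (chiral-phase chromatography or crystallization at 8). Fallback: change the initiating event from proton to iodonium. From 5, N-iodosuccinimide with a stoichiometric chiral binaphthol-derived phosphoramidite promoter (toluene, −40 °C) gives (13Z)-3β-iodolabda-7,13-dien-15-yl acetate F1, with equatorial iodine and the same ring fusion. Radical deiodination (Bu3SnH, azobisisobutyronitrile, benzene, 80 °C) comes back to the route at 7.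

Step 3 (allylic oxidation). Risks are competing oxidation at C12 or C16 next to the side-chain alkene, at C9 or C17, and over-oxidation. Fallback: replace C–H oxidation by electrophilic addition and transposition. From 7, PhSeCl in MeCN/H2O adds anti and Markovnikov to the more electron-rich ring alkene to give (13Z)-8β-hydroxy-7α-(phenylseleno)labd-13-en-15-yl acetate F2 (the C7/C8 epimer pair would converge as well). H2O2/pyridine then gives, by selenoxide syn-elimination toward C6, the tertiary allylic alcohol (13Z)-8β-hydroxylabda-6,13-dien-15-yl acetate F3. Pyridinium chlorochromate (C5H5NH)(CrO3Cl) in CH2Cl2 effects the oxidative 1,3-transposition (Babler–Dauben) and comes back to the route at 8.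

Step 4 (dienolate acetoxylation). Risks are kinetic deprotonation at C17 (giving the 8(17)-ene) or C5, enolization of the C15 acetate, γ-attack, and isomerization of 11 to the conjugated enol acetate. Fallback: reduce first and use an ene reaction. From 8, NaBH4/CeCl3·7H2O (MeOH, −78 °C) gives (13Z)-6β-hydroxylabda-7,13-dien-15-yl acetate F4. A Schenck ene reaction with singlet oxygen (O2, tetraphenylporphyrin, hν, CH2Cl2, 0 °C) on the α face, with abstraction of 9α-H, gives (13Z)-7α-hydroperoxy-6β-hydroxylabda-8,13-dien-15-yl acetate F5. PPh3 reduces it to (13Z)-6β,7α-dihydroxylabda-8,13-dien-15-yl acetate F6. Ac2O/pyridine acetylates only the 7α-OH, because the 6β-OH is shielded by two syn-axial methyls, and the sequence comes back to the route at 12.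

**Further compounds**
F1 | step 2 | (13Z)-3β-iodolabda-7,13-dien-15-yl acetate | CC(=O)OC/C=C(/C)CC[C@H]1C(C)=CC[C@H]2C(C)(C)[C@@H](I)CC[C@]12C
F2 | step 3 | (13Z)-8β-hydroxy-7α-(phenylseleno)labd-13-en-15-yl acetate | CC(=O)OC/C=C(/C)CC[C@H]1[C@@](C)(O)[C@H]([Se]c3ccccc3)C[C@H]2C(C)(C)CCC[C@]12C
F3 | step 3 | (13Z)-8β-hydroxylabda-6,13-dien-15-yl acetate | CC(=O)OC/C=C(/C)CC[C@H]1[C@@](C)(O)C=C[C@H]2C(C)(C)CCC[C@]12C
F4 | step 4 | (13Z)-6β-hydroxylabda-7,13-dien-15-yl acetate | CC(=O)OC/C=C(/C)CC[C@H]1C(C)=C[C@@H](O)[C@H]2C(C)(C)CCC[C@]12C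
F5 | step 4 | (13Z)-7α-hydroperoxy-6β-hydroxylabda-8,13-dien-15-yl acetate | CC(=O)OC/C=C(/C)CCC1=C(C)[C@H](OO)[C@@H](O)[C@H]2C(C)(C)CCC[C@]12C
F6 | step 4 | (13Z)-6β,7α-dihydroxylabda-8,13-dien-15-yl acetate | CC(=O)OC/C=C(/C)CCC1=C(C)[C@H](O)[C@@H](O)[C@H]2C(C)(C)CCC[C@]12C
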